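The benzene ring of the target is read as a folded tetraketide: meta-related oxygens on C2 and C4, the pentadecyl chain on C6 and, on C1, an acetoxy group that can descend from a carboxyl carbon form the resorcylate pattern. Everything rests on disconnecting the C1–C6 ring bond. In a single operation, mild base folds the open-chain diketo-dioxinone 7 (palmitoyl–CH2–CO–CH2 on a 2,2-dimethyl-1,3-dioxin-4-one) by intramolecular aldol condensation and aromatises it to benzodioxinone 9, with both oxygens, the chain and the C1 carbon handle in place. That carbon then becomes the acetate carbonyl through a methyl ketone and Baeyer–Villiger oxygen insertion, benzyl ethers protecting both phenols.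

Key step: step 4

Remark: C1–C6 denote the benzene carbons of the target (C1 bears the acetate, C2 and C4 the hydroxyls, C6 the chain); lithium enolates and phenoxides of numbered compounds are treated as forms of those compounds and are not numbered separately.

Step 1
Reactants: 1 2,2,6-trimethyl-4H-1,3-dioxin-4-one; 2 acetyl chloride
Product: 3 2,2-dimethyl-6-(2-oxopropyl)-4H-1,3-dioxin-4-one
Conditions: 1 (2.0 equiv), LiN(SiMe3)2 (2.0 equiv), THF, −78 °C; then 2 (1.0 equiv), −78 °C; then 1 M HCl
Reagents that add atoms: none
Why: LiN(SiMe3)2 removes a proton from the C6 methyl group of the vinylogous ester to give the lithium dienolate, which is C-acylated at its γ-carbon by the acid chloride (vinylogous Claisen-type acylation), the second equivalent of dienolate taking up the acidic proton of the β-keto product so that the acetyl chloride is fully used.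

Step 2
Reactants: 4 hexadecanoyl chloride
Product: 5 N-methoxy-N-methylhexadecanamide
Conditions: MeNH(OMe)·HCl, K2CO3, CH2Cl2/H2O, 0 °C to rt
Reagents that add atoms: N,O-dimethylhydroxylamine hydrochloride, CNOC.Cl
Why: Schotten–Baumann N-acylation of the hydroxylamine by the acid chloride is fast and clean and should give the Weinreb amide, an acyl donor that reacts with a carbanion only once.

Step 3
Reactants: 3 2,2-dimethyl-6-(2-oxopropyl)-4H-1,3-dioxin-4-one; 5 N-methoxy-N-methylhexadecanamide
Product: 7 6-(2,4-dioxononadecyl)-2,2-dimethyl-4H-1,3-dioxin-4-one, via dilithium tetrahedral adduct 6 (not isolated)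
Conditions: 3 (1.5 equiv), LiN(iPr)2 (3.1 equiv), THF, −78 °C; then 5 (1.0 equiv), −78 to −30 °C; then cold 1 M HCl; crude product taken on without chromatography
Reagents that add atoms: none
Why: Two equivalents of LiN(iPr)2 convert 3 into its dianion, whose methyl-derived terminal carbanion is the most reactive site and adds to the amide carbonyl (crossed Claisen acylation in the form of a Weinreb ketone synthesis); the chelated adduct 6 should persist until the acidic quench, so the acidic 1,3-diketone never meets the dianion and neither double acylation nor proton quench by the product is expected.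

Step 4
Reactants: 7 6-(2,4-dioxononadecyl)-2,2-dimethyl-4H-1,3-dioxin-4-one
Product: 9 7-hydroxy-2,2-dimethyl-5-pentadecyl-4H-1,3-benzodioxin-4-one, via aldol carbinol 8 (not isolated)
Conditions: Et3N (5 equiv), CH2Cl2, rt; then 1 M HCl wash
Reagents that add atoms: none
Why: Triethylamine enolises the 1,3-diketone towards the dioxinone, giving an extended enolate whose nucleophilic terminus is C5 of the dioxinone ring (the carbon next to the lactone carbonyl); this carbon adds to the palmitoyl ketone carbon in an intramolecular aldol reaction that forms the C1–C6 bond of the future benzene ring and gives carbinol 8. The closure is a 6-(enolendo)-exo-trig cyclisation and produces the carbocyclic ring, the only ring made in the step. β-Elimination of water from 8 (E1cB, assisted by the ring ketone) and tautomerisation of that ketone to the phenol should then deliver the aromatic ring, so the carbinol centre of 8, formed as a racemate, is erased and no stereocentre needs control. The closest known reaction type is the biomimetic aldol cyclisation–dehydration of 3,5,7-triketo acid derivatives to resorcylates. The selectivity required is aldol folding instead of Claisen folding (attack of the chain on the carboxyl carbon, which would lead to an acylphloroglucinol) or O-cyclisation to a pyranone; it is secured because the carboxyl group and its β-enol are tied up in the dioxinone as a weakly electrophilic vinylogous carbonate, because C5 is held cis to the chain at a six-ring distance from the terminal ketone, and because the mild amine base does not open the dioxinone.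

Step 5
Reactants: 9 7-hydroxy-2,2-dimethyl-5-pentadecyl-4H-1,3-benzodioxin-4-one
Product: 10 7-(benzyloxy)-2,2-dimethyl-5-pentadecyl-4H-1,3-benzodioxin-4-one
Conditions: BnBr, K2CO3, acetone, reflux
Reagents that add atoms: benzyl bromide, BrCc1ccccc1
Why: Williamson etherification of the only free phenol (the C4 hydroxyl), which is acidic because it lies para to the lactone carbonyl, with a base too weak and too poorly nucleophilic to open the acylal lactone.

Step 6
Reactants: 10 7-(benzyloxy)-2,2-dimethyl-5-pentadecyl-4H-1,3-benzodioxin-4-one
Product: 12 1-[4-(benzyloxy)-2-hydroxy-6-pentadecylphenyl]ethan-1-one, via lithium hemiketal alkoxide 11 (not isolated)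
Conditions: MeLi (2.2 equiv), THF, −78 °C; then aq. NH4Cl, −78 °C to rt
Reagents that add atoms: methyllithium, [Li]C
Why: 1,2-Addition of methyllithium to the lactone carbonyl (nucleophilic acyl substitution on a salicylate acetonide) should give the cyclic hemiketal alkoxide 11, which is kept cold and on protonation breaks down to the ortho-hydroxy methyl ketone with loss of acetone; any ketone set free earlier is shielded from a second addition by its ortho-phenoxide and its two ortho substituents.

Step 7
Reactants: 12 1-[4-(benzyloxy)-2-hydroxy-6-pentadecylphenyl]ethan-1-one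
Product: 13 1-[2,4-bis(benzyloxy)-6-pentadecylphenyl]ethan-1-one
Conditions: BnBr, K2CO3, DMF, 60 °C
Reagents that add atoms: benzyl bromide, BrCc1ccccc1
Why: Williamson etherification of the C2 phenol, which is hydrogen-bonded to the ketone and therefore needs DMF and gentle heating, while K2CO3 is too weak to enolise the methyl ketone towards C-benzylation.

Step 8
Reactants: 13 1-[2,4-bis(benzyloxy)-6-pentadecylphenyl]ethan-1-one
Product: 14 2,4-bis(benzyloxy)-6-pentadecylphenyl acetate
Conditions: mCPBA (1.5 equiv), CH2Cl2, 0 °C to rt
Reagents that add atoms: 3-chloroperoxybenzoic acid (mCPBA), OOC(=O)c1cccc(Cl)c1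
Why: Baeyer–Villiger oxidation, in which the peracid adds to the ketone (twisted out of conjugation by its two ortho substituents) and the electron-rich 2,4-dialkoxyaryl group of the Criegee adduct migrates far more readily than methyl, so that oxygen is inserted between C1 and the acyl carbon and the former carboxyl carbon ends as the acetate carbonyl.

Step 9
Reactants: 14 2,4-bis(benzyloxy)-6-pentadecylphenyl acetate
Product: 15 2,4-dihydroxy-6-pentadecylphenyl acetate
Conditions: H2 (1 atm), 10% Pd/C, EtOAc, rt
Reagents that add atoms: none
Why: Catalytic hydrogenolysis of the two benzyl aryl ethers under neutral conditions without base or alcohol should leave the aryl acetate untouched and give no opening for acetyl migration from O1 to the neighbouring O2.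

Compound list
1 | 2,2,6-trimethyl-4H-1,3-dioxin-4-one | CC1=CC(=O)OC(C)(C)O1 | starting material
2 | acetyl chloride | CC(Cl)=O | starting material
3 | 2,2-dimethyl-6-(2-oxopropyl)-4H-1,3-dioxin-4-one | CC(=O)CC1=CC(=O)OC(C)(C)O1 | intermediate
4 | hexadecanoyl chloride | CCCCCCCCCCCCCCCC(Cl)=O | starting material
5 | N-methoxy-N-methylhexadecanamide | CCCCCCCCCCCCCCCC(=O)N(C)OC | intermediate
6 | dilithium salt of the tetrahedral adduct of the dianion of 3 with 5 (hemiaminal alkoxide and ketone enolate, racemic, not isolated) | CCCCCCCCCCCCCCCC([O-])(N(C)OC)CC([O-])=CC1=CC(=O)OC(C)(C)O1.[Li+].[Li+] | intermediate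
7 | 6-(2,4-dioxononadecyl)-2,2-dimethyl-4H-1,3-dioxin-4-one | CCCCCCCCCCCCCCCC(=O)CC(=O)CC1=CC(=O)OC(C)(C)O1 | intermediate
8 | 5-hydroxy-2,2-dimethyl-5-pentadecyl-5,6-dihydro-4H-1,3-benzodioxine-4,7(8H)-dione (racemic, not isolated) | CCCCCCCCCCCCCCCC1(O)CC(=O)CC2=C1C(=O)OC(C)(C)O2 | intermediate
9 | 7-hydroxy-2,2-dimethyl-5-pentadecyl-4H-1,3-benzodioxin-4-one | CCCCCCCCCCCCCCCc1cc(O)cc2OC(C)(C)OC(=O)c12 | intermediate
10 | 7-(benzyloxy)-2,2-dimethyl-5-pentadecyl-4H-1,3-benzodioxin-4-one | CCCCCCCCCCCCCCCc1cc(OCc3ccccc3)cc2OC(C)(C)OC(=O)c12 | intermediate
11 | lithium 7-(benzyloxy)-2,2,4-trimethyl-5-pentadecyl-4H-1,3-benzodioxin-4-olate (racemic, not isolated) | CCCCCCCCCCCCCCCc1cc(OCc3ccccc3)cc2OC(C)(C)OC(C)([O-])c12.[Li+] | intermediate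
12 | 1-[4-(benzyloxy)-2-hydroxy-6-pentadecylphenyl]ethan-1-one | CCCCCCCCCCCCCCCc1cc(OCc2ccccc2)cc(O)c1C(C)=O | intermediate
13 | 1-[2,4-bis(benzyloxy)-6-pentadecylphenyl]ethan-1-one | CCCCCCCCCCCCCCCc1cc(OCc2ccccc2)cc(OCc2ccccc2)c1C(C)=O | intermediate
14 | 2,4-bis(benzyloxy)-6-pentadecylphenyl acetate | CCCCCCCCCCCCCCCc1cc(OCc2ccccc2)cc(OCc2ccccc2)c1OC(C)=O | intermediate
15 | 2,4-dihydroxy-6-pentadecylphenyl acetate | CCCCCCCCCCCCCCCc1cc(O)cc(O)c1OC(C)=O | target

Total step count: 9.
Longest linear sequence: 8 steps (steps 1, 3, 4, 5, 6, 7, 8, 9 from compound 1); step 2 is a one-step side branch.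

Steps most likely to fail

Step 4 (key step). The folding may stall at the carbinol stage or revert by retro-aldol. Alternatively the chain may close through oxygen or through attack on the carboxyl carbon once the dioxinone is opened, which would divert material from the resorcylate. The fallback sets out from 7 and returns at 9; it unmasks the carboxyl end first and aromatises the open-chain triketo ester. Heating 7 with benzyl alcohol in toluene at 110 °C should expel acetone by retro-hetero-Diels–Alder fragmentation and trap the acylketene as benzyl 3,5,7-trioxodocosanoate F1. Treatment with Cs2CO3 in THF followed by acidification should bring about the same aldol folding and dehydration to benzyl 2,4-dihydroxy-6-pentadecylbenzoate F2. Hydrogenolysis (H2, 10% Pd/C, EtOAc, rt) should give 2,4-dihydroxy-6-pentadecylbenzoic acid F3 without heating that could cause decarboxylation. Acetonide formation with acetone, trifluoroacetic anhydride and trifluoroacetic acid at 0 °C to rt then closes the benzodioxinone 9.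

Step 6. The tetrahedral adduct may collapse in the flask so that a second methyl group adds and a tertiary carbinol results, or the addition may stop short through enolisation. The fallback sets out from 10 and returns at 13, and builds the acetyl group in two separate carbonyl operations. Reduction of 10 with iBu2AlH in CH2Cl2 at −78 °C, an established way from salicylate acetonides to salicylaldehydes, should give 4-(benzyloxy)-2-hydroxy-6-pentadecylbenzaldehyde F4. Benzylation (BnBr, K2CO3, DMF) should give 2,4-bis(benzyloxy)-6-pentadecylbenzaldehyde F5. Addition of MeMgBr in THF at 0 °C should give racemic 1-[2,4-bis(benzyloxy)-6-pentadecylphenyl]ethan-1-ol F6, and oxidation with Dess–Martin periodinane in CH2Cl2 should deliver ketone 13.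

Step 3. Dianion formation may be incomplete, proton exchange may consume the carbanion, or the sensitive tricarbonyl product may cyclise or decompose during work-up, so that the acylation gives little usable material. The fallback sets out from 3 and returns at 7, and replaces the acylation by an aldol addition followed by oxidation. The dianion of 3 (LiN(iPr)2, THF, −78 °C) is added to commercial hexadecanal; the alkoxide formed is not acidic enough to disturb the dianion, and racemic 6-(4-hydroxy-2-oxononadecyl)-2,2-dimethyl-4H-1,3-dioxin-4-one F7 should result. Oxidation of this β-hydroxy ketone with Dess–Martin periodinane in CH2Cl2 at rt should give the 1,3-diketone 7.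

Further compounds
F1 | step 4 | benzyl 3,5,7-trioxodocosanoate | CCCCCCCCCCCCCCCC(=O)CC(=O)CC(=O)CC(=O)OCc1ccccc1
F2 | step 4 | benzyl 2,4-dihydroxy-6-pentadecylbenzoate | CCCCCCCCCCCCCCCc1cc(O)cc(O)c1C(=O)OCc1ccccc1
F3 | step 4 | 2,4-dihydroxy-6-pentadecylbenzoic acid | CCCCCCCCCCCCCCCc1cc(O)cc(O)c1C(O)=O
F4 | step 6 | 4-(benzyloxy)-2-hydroxy-6-pentadecylbenzaldehyde | CCCCCCCCCCCCCCCc1cc(OCc2ccccc2)cc(O)c1C=O
F5 | step 6 | 2,4-bis(benzyloxy)-6-pentadecylbenzaldehyde | CCCCCCCCCCCCCCCc1cc(OCc2ccccc2)cc(OCc2ccccc2)c1C=O
F6 | step 6 | 1-[2,4-bis(benzyloxy)-6-pentadecylphenyl]ethan-1-ol (racemic) | CCCCCCCCCCCCCCCc1cc(OCc2ccccc2)cc(OCc2ccccc2)c1C(C)O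
F7 | step 3 | 6-(4-hydroxy-2-oxononadecyl)-2,2-dimethyl-4H-1,3-dioxin-4-one (racemic) | CCCCCCCCCCCCCCCC(O)CC(=O)CC1=CC(=O)OC(C)(C)O1
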